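**Retrosynthetic overview**

1. The C6 side chain comes off last: the bicyclic enol with a free C6–H (a 5-hydroxy-2,3-dihydro-4H-chromene-4,7(8H)-dione) adds to (E)-hex-2-enal under iminium catalysis, which sets the side-chain centre, and the aldehyde is oxidised to the acid.
2. The bicyclic core is cut at the C4a–C8a bond and at the C5–C6 bond of the carbocycle (chromene numbering) in the same operation, which unfolds both rings into one acyclic chain.
3. Enabling feature: C5, C7 and C8a carry oxygen in a 1,3,5-pattern and C8a, bonded to the pyran oxygen O1, is at the carboxylic acid oxidation level. The bicycle is therefore a folded triketide in which C8a is the ester carbonyl of the C2–OH, C4a the CH2 of a β-keto ester and C6 the CH3 of a methyl ketone, while quaternary C8 (no α-H) blocks enolisation and aromatisation.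
4. The acyclic chain is assembled from an Evans syn-aldol alcohol (C2, C3), acetoacetylation, alkylation with (S)-lavandulyl iodide (Evans alkylation) and an auxiliary-controlled prenylation that sets C8.
5. Ring order: dihydropyranone first (C4a–C8a bond, then dehydration onto O1), carbocycle second (C5–C6 Dieckmann closure), both in one flask.

Key step: step 14

Assumption (remark on step 11): the lithiated valine enamine is taken to alkylate on one face of its tridentate lithium chelate, which for tert-butyl (R)-valinate in toluene/HMPA is taken to be the Re face of C2. If the sense proves opposite, tert-butyl (S)-valinate is used and nothing else changes.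

**Route**

Step 1
Reactants: 1 (S)-4-benzyl-1,3-oxazolidin-2-one; 2 3-methylbut-2-enoyl chloride
Product: 3 (S)-4-benzyl-3-(3-methylbut-2-enoyl)-1,3-oxazolidin-2-one
Conditions: n-BuLi, THF, −78 °C; then 2, −78 → 0 °C
Reagents that add atoms: 3-methylbut-2-enoyl chloride (2), CC(C)=CC(=O)Cl
Why: N-acylation of the lithiated oxazolidinone by the acid chloride (standard Evans imide formation) is fast at −78 °C and creates no stereocentre.

Step 2
Reactants: 3; 4 1-bromo-3-methylbut-2-ene (prenyl bromide)
Product: 5 (S)-4-benzyl-3-[(2S)-5-methyl-2-(prop-1-en-2-yl)hex-4-enoyl]-1,3-oxazolidin-2-one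
Conditions: NaN(SiMe3)2, THF, −78 °C; then 4, −78 → −40 °C
Reagents that add atoms: prenyl bromide (4), CC(C)=CCBr
Why: Evans deconjugative α-alkylation, in which γ-deprotonation gives the sodium-chelated (Z)-dienolate and prenyl bromide enters at Cα anti to the benzyl group of the auxiliary, which sets the (S) centre of the lavandulyl unit.

Step 3
Reactants: 5
Product: 6 (2S)-5-methyl-2-(prop-1-en-2-yl)hex-4-en-1-ol, (S)-lavandulol
Conditions: LiBH4, H2O (1 equiv), Et2O, 0 °C
Reagents that add atoms: none
Why: LiBH4 reductive cleavage of the N-acyloxazolidinone should give the primary alcohol and the free auxiliary without touching the β,γ-alkene or the α-stereocentre.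

Step 4
Reactants: 6
Product: 7 (3S)-3-(iodomethyl)-2,6-dimethylhepta-1,5-diene, (S)-lavandulyl iodide
Conditions: PPh3, iodine, imidazole, CH2Cl2, 0 °C
Reagents that add atoms: iodine, [I][I]
Why: Appel-type iodination converts the primary alcohol into the iodide under neutral conditions that leave both alkenes and the adjacent stereocentre untouched.

Step 5
Reactants: 8 (S)-4-benzyl-3-propanoyl-1,3-oxazolidin-2-one; 9 acetaldehyde
Product: 10 (S)-4-benzyl-3-[(2S,3R)-3-hydroxy-2-methylbutanoyl]-1,3-oxazolidin-2-one
Conditions: Bu2BOTf, i-Pr2NEt, CH2Cl2, 0 °C; then 9, −78 → 0 °C; pH 7 buffer, MeOH, H2O2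
Reagents that add atoms: acetaldehyde (9), CC=O
Why: Evans syn-aldol reaction, in which the (Z)-boron enolate reacts with acetaldehyde through a Zimmerman–Traxler chair and the auxiliary dictates the enolate face, giving the (2S,3R) syn pair that becomes the cis-2,3-dimethyl unit.

Step 6
Reactants: 10
Product: 11 (2S,3R)-3-hydroxy-2-methylbutanoic acid
Conditions: LiOH, H2O2, THF/H2O, 0 °C; then Na2SO3; HCl to pH 2
Reagents that add atoms: hydrogen peroxide (acting as LiOOH), OO
Why: LiOOH attacks the exocyclic imide carbonyl selectively (standard auxiliary hydrolysis) at 0 °C, where neither retro-aldol cleavage nor epimerisation of the α-centre should occur.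

Step 7
Reactants: 11; 12 3-bromoprop-1-ene (allyl bromide)
Product: 13 prop-2-en-1-yl (2S,3R)-3-hydroxy-2-methylbutanoate
Conditions: KHCO3, DMF, rt
Reagents that add atoms: allyl bromide (12), C=CCBr
Why: SN2 O-alkylation of the carboxylate with a bicarbonate base esterifies the acid without touching the secondary alcohol or the α-centre, and the allyl ester can later be removed under neutral conditions.

Step 8
Reactants: 13; 14 2,2,6-trimethyl-4H-1,3-dioxin-4-one
Product: 15 prop-2-en-1-yl (2S,3R)-2-methyl-3-[(3-oxobutanoyl)oxy]butanoate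
Conditions: toluene, 110 °C, acetone distilled off
Reagents that add atoms: 2,2,6-trimethyl-4H-1,3-dioxin-4-one (14), CC1=CC(=O)OC(C)(C)O1
Why: thermal retro-[4+2] of the dioxinone releases acetylketene, which acylates the secondary alcohol (acetoacetylation) under neutral conditions, so the O–C bond of the future pyranone is made as an ester with both stereocentres intact.

Step 9
Reactants: 15; 7
Product: 16 prop-2-en-1-yl (2S,3R)-3-{[(4R)-2-acetyl-7-methyl-4-(prop-1-en-2-yl)oct-6-enoyl]oxy}-2-methylbutanoate (both C2 epimers of the octenoyl chain)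
Conditions: NaH, DMF, 0 °C; then 7, 40 °C
Reagents that add atoms: (S)-lavandulyl iodide (7), C=C(C)[C@@H](CI)CC=C(C)C
Why: acetoacetic ester alkylation, in which the soft sodium enolate of the β-keto ester should displace iodide from the primary iodide (SN2) in preference to elimination, and the epimer mixture at the new centre is irrelevant because that centre is planarised in the next step.

Step 10
Reactants: 16; 17 tert-butyl (R)-valinate
Product: 18 (Z)-β-enamino ester of 16 with tert-butyl (R)-valinate (N–H hydrogen-bonded to the ester carbonyl)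
Conditions: AcOH (cat), 4 Å molecular sieves, toluene, 60 °C
Reagents that add atoms: tert-butyl (R)-valinate (17), CC(C)[C@@H](N)C(=O)OC(C)(C)C
Why: condensation of the ketone of a β-keto ester with a primary amine gives the hydrogen-bonded (Z)-β-enamino ester, which funnels both epimers of 16 into one compound and installs the valine auxiliary.

Step 11
Reactants: 18; 4 prenyl bromide
Product: 20 prop-2-en-1-yl (2S,3R)-3-{[(2S,4R)-2-acetyl-7-methyl-2-(3-methylbut-2-en-1-yl)-4-(prop-1-en-2-yl)oct-6-enoyl]oxy}-2-methylbutanoate, via ketimine 19 (not isolated)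
Conditions: LiN(i-Pr)2, toluene, −78 °C; HMPA; 4, −78 → −20 °C; then 10% aq citric acid, THF, rt
Reagents that add atoms: prenyl bromide (4), CC(C)=CCBr; water, O
Why: asymmetric alkylation of an α-alkyl β-keto ester through its chiral valine enamine, in which the N-lithiated enamino ester is a rigid tridentate lithium chelate (enamine N, ester C=O, valinate C=O) whose valine stereocentre differentiates the two faces, so prenyl bromide should add to the Re face of C2 and set the quaternary (S) centre under auxiliary control before mild acid hydrolyses the ketimine.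

Step 12
Reactants: 20
Product: 21 (2S,3R)-3-{[(2S,4R)-2-acetyl-7-methyl-2-(3-methylbut-2-en-1-yl)-4-(prop-1-en-2-yl)oct-6-enoyl]oxy}-2-methylbutanoic acid
Conditions: Pd(PPh3)4 (5 mol %), morpholine, THF, rt
Reagents that add atoms: none
Why: Tsuji–Trost-type allyl transfer to morpholine catalysed by zerovalent palladium frees the acid under neutral conditions that should not affect the trisubstituted and 1,1-disubstituted alkenes, the quaternary β-keto ester or the epimerisable α-centre.

Step 13
Reactants: 21; 22 potassium ethyl malonate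
Product: 24 ethyl (4S,5R)-5-{[(2S,4R)-2-acetyl-7-methyl-2-(3-methylbut-2-en-1-yl)-4-(prop-1-en-2-yl)oct-6-enoyl]oxy}-4-methyl-3-oxohexanoate, via acyl imidazolide 23 (not isolated)
Conditions: 1,1'-carbonyldiimidazole, THF, rt; then 22, MgCl2, Et3N, MeCN, rt → 40 °C; aq citric acid
Reagents that add atoms: potassium ethyl malonate (22), CCOC(=O)CC(=O)[O-].[K+]; 1,1'-carbonyldiimidazole, O=C(n1ccnc1)n1ccnc1 (its imidazolyl group is in 23 only)
Why: Masamune-type homologation, in which the acyl imidazolide is C-acylated by the magnesium enolate of the malonate half-ester and decarboxylates to the β-keto ester under nearly neutral conditions that should preserve the α-methyl centre and the β-acyloxy group.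

Step 14
Reactants: 24
Product: 27 (2R,3S,8R)-5-hydroxy-2,3-dimethyl-8-(3-methylbut-2-en-1-yl)-8-[(2R)-5-methyl-2-(prop-1-en-2-yl)hex-4-en-1-yl]-2,3-dihydro-4H-chromene-4,7(8H)-dione, via hydroxy triketo ester 25 (not isolated), via pyranone ester 26 (not isolated)
Conditions: NaN(SiMe3)2 (1.05 equiv), THF, −78 → 40 °C; AcOH (1.2 equiv), 4 Å molecular sieves, 45 °C; NaN(SiMe3)2 (3.5 equiv), −78 → 0 °C; aq NH4Cl
Reagents that add atoms: none
Why: the first equivalent of NaN(SiMe3)2 deprotonates only the β-keto ester, and its enolate carbon (future C4a) attacks the ester carbonyl (future C8a) through a six-membered transition state, so that the acyl group migrates from O to C (Baker–Venkataraman-type acyl shift, the route from β-acyloxy ketones to dihydropyranones) and the stabilised triketonate of 25 results. On buffering with AcOH the freed C2 hydroxyl adds back to the C8a ketone (6-exo-trig hemiketalisation) and water is lost across C4a–C8a in a Knoevenagel-type elimination, which closes the pyranone ring as 26. Excess amide base then removes a methyl ketone proton under kinetic control and the enolate (future C6) attacks the ester carbonyl (future C5) in a 6-exo-trig Dieckmann condensation that closes the carbocycle and is pulled forward by formation of the vinylogous acid enolate of 27; the closest known reaction type for the whole sequence is the Claisen–Dieckmann cyclisation of 3,5-dioxo esters to acylphloroglucinol-type triones. No stereocentre is formed: quaternary C8 has no α-hydrogen, and C2 and C3 should be carried through because C3–H is flanked by a ketone that is held as an enolate in the first stage and is removed more slowly than the CH3 protons in the last. The regiochemistry of the pyran oxygen (O1 on C8a, not on C5) is secured by the substrate, because the C2 oxygen arrives as the ester of the C8a carboxyl and the pyranone closes while C5 is still an ester. The competition between Dieckmann closure onto C5 and aldol closure onto the C4 ketone is decided by the new C4a=C8a double bond, which holds the ester cis and the ketone trans to the C8 side chain, helped by the Thorpe–Ingold effect of quaternary C8.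

Step 15
Reactants: 27; 28 (E)-hex-2-enal
Product: 29 (3R)-3-[(2R,3S,8R)-5-hydroxy-2,3-dimethyl-8-(3-methylbut-2-en-1-yl)-8-[(2R)-5-methyl-2-(prop-1-en-2-yl)hex-4-en-1-yl]-4,7-dioxo-3,4,7,8-tetrahydro-2H-chromen-6-yl]hexanal (in equilibrium with its cyclic hemiacetals)
Conditions: (S)-α,α-diphenylprolinol trimethylsilyl ether (20 mol %), PhCO2H (20 mol %), CH2Cl2, 0 °C → rt
Reagents that add atoms: (E)-hex-2-enal (28), CCC/C=C/C=O
Why: iminium-catalysed Michael addition of a cyclic 1,3-dicarbonyl C–H acid to an enal, in which C6 is the only enolisable ring carbon and the diphenyl(silyloxy)methyl group shields one face of the (E)-iminium ion, so that C6 should add to the open face of C3 of hexenal and set the (R) side-chain centre under catalyst control.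

Step 16
Reactants: 29
Product: 30 (3R)-3-[(2R,3S,8R)-5-hydroxy-2,3-dimethyl-8-(3-methylbut-2-en-1-yl)-8-[(2R)-5-methyl-2-(prop-1-en-2-yl)hex-4-en-1-yl]-4,7-dioxo-3,4,7,8-tetrahydro-2H-chromen-6-yl]hexanoic acid (target)
Conditions: NaClO2, NaH2PO4, 2-methylbut-2-ene, t-BuOH/H2O, 0 °C → rt
Reagents that add atoms: sodium chlorite, [Na+].[O-]Cl=O
Why: Pinnick oxidation converts the aldehyde, which is available from its lactol forms by ring–chain tautomerism, into the acid under buffered, base-free conditions, so the cis-2,3-dimethyl centre next to the ketone should not epimerise and the alkene scavenger protects the prenyl groups from HOCl.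

**Compound list**

1 | (S)-4-benzyl-1,3-oxazolidin-2-one | O=C1N[C@@H](Cc2ccccc2)CO1 | starting material
2 | 3-methylbut-2-enoyl chloride | CC(C)=CC(=O)Cl | starting material
3 | (S)-4-benzyl-3-(3-methylbut-2-enoyl)-1,3-oxazolidin-2-one | CC(C)=CC(=O)N1[C@@H](Cc2ccccc2)COC1=O | intermediate
4 | 1-bromo-3-methylbut-2-ene (prenyl bromide) | CC(C)=CCBr | starting material
5 | (S)-4-benzyl-3-[(2S)-5-methyl-2-(prop-1-en-2-yl)hex-4-enoyl]-1,3-oxazolidin-2-one | O=C([C@@H](CC=C(C)C)C(C)=C)N1[C@@H](Cc2ccccc2)COC1=O | intermediate
6 | (2S)-5-methyl-2-(prop-1-en-2-yl)hex-4-en-1-ol, (S)-lavandulol | OC[C@@H](CC=C(C)C)C(C)=C | intermediate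
7 | (3S)-3-(iodomethyl)-2,6-dimethylhepta-1,5-diene, (S)-lavandulyl iodide | C=C(C)[C@@H](CI)CC=C(C)C | intermediate
8 | (S)-4-benzyl-3-propanoyl-1,3-oxazolidin-2-one | CCC(=O)N1[C@@H](Cc2ccccc2)COC1=O | starting material
9 | acetaldehyde | CC=O | starting material
10 | (S)-4-benzyl-3-[(2S,3R)-3-hydroxy-2-methylbutanoyl]-1,3-oxazolidin-2-one | O[C@H](C)[C@H](C)C(=O)N1[C@@H](Cc2ccccc2)COC1=O | intermediate
11 | (2S,3R)-3-hydroxy-2-methylbutanoic acid | O[C@H](C)[C@H](C)C(=O)O | intermediate
12 | 3-bromoprop-1-ene (allyl bromide) | C=CCBr | starting material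
13 | prop-2-en-1-yl (2S,3R)-3-hydroxy-2-methylbutanoate | O[C@H](C)[C@H](C)C(=O)OCC=C | intermediate
14 | 2,2,6-trimethyl-4H-1,3-dioxin-4-one | CC1=CC(=O)OC(C)(C)O1 | starting material
15 | prop-2-en-1-yl (2S,3R)-2-methyl-3-[(3-oxobutanoyl)oxy]butanoate | CC(=O)CC(=O)O[C@H](C)[C@H](C)C(=O)OCC=C | intermediate
16 | prop-2-en-1-yl (2S,3R)-3-{[(4R)-2-acetyl-7-methyl-4-(prop-1-en-2-yl)oct-6-enoyl]oxy}-2-methylbutanoate (C2 epimers) | CC(=O)C(C[C@@H](CC=C(C)C)C(C)=C)C(=O)O[C@H](C)[C@H](C)C(=O)OCC=C | intermediate
17 | tert-butyl (R)-valinate | CC(C)[C@@H](N)C(=O)OC(C)(C)C | starting material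
18 | (Z)-β-enamino ester of 16 with tert-butyl (R)-valinate, prop-2-en-1-yl (2S,3R)-3-{[(2Z,4R)-2-(1-{[(2R)-1-tert-butoxy-3-methyl-1-oxobutan-2-yl]amino}ethylidene)-7-methyl-4-(prop-1-en-2-yl)oct-6-enoyl]oxy}-2-methylbutanoate | C/C(N[C@H](C(C)C)C(=O)OC(C)(C)C)=C(\C[C@@H](CC=C(C)C)C(C)=C)C(=O)O[C@H](C)[C@H](C)C(=O)OCC=C | intermediate
19 | ketimine of 20 with tert-butyl (R)-valinate (C=N at the acetyl carbon) | CC(=N[C@H](C(C)C)C(=O)OC(C)(C)C)[C@](CC=C(C)C)(C[C@@H](CC=C(C)C)C(C)=C)C(=O)O[C@H](C)[C@H](C)C(=O)OCC=C | intermediate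
20 | prop-2-en-1-yl (2S,3R)-3-{[(2S,4R)-2-acetyl-7-methyl-2-(3-methylbut-2-en-1-yl)-4-(prop-1-en-2-yl)oct-6-enoyl]oxy}-2-methylbutanoate | CC(=O)[C@](CC=C(C)C)(C[C@@H](CC=C(C)C)C(C)=C)C(=O)O[C@H](C)[C@H](C)C(=O)OCC=C | intermediate
21 | (2S,3R)-3-{[(2S,4R)-2-acetyl-7-methyl-2-(3-methylbut-2-en-1-yl)-4-(prop-1-en-2-yl)oct-6-enoyl]oxy}-2-methylbutanoic acid | CC(=O)[C@](CC=C(C)C)(C[C@@H](CC=C(C)C)C(C)=C)C(=O)O[C@H](C)[C@H](C)C(=O)O | intermediate
22 | potassium ethyl malonate | CCOC(=O)CC(=O)[O-].[K+] | starting material
23 | N-acyl imidazole (imidazolide) of 21 | CC(=O)[C@](CC=C(C)C)(C[C@@H](CC=C(C)C)C(C)=C)C(=O)O[C@H](C)[C@H](C)C(=O)n1ccnc1 | intermediate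
24 | ethyl (4S,5R)-5-{[(2S,4R)-2-acetyl-7-methyl-2-(3-methylbut-2-en-1-yl)-4-(prop-1-en-2-yl)oct-6-enoyl]oxy}-4-methyl-3-oxohexanoate | CC(=O)[C@](CC=C(C)C)(C[C@@H](CC=C(C)C)C(C)=C)C(=O)O[C@H](C)[C@H](C)C(=O)CC(=O)OCC | intermediate
25 | ethyl (4S,5R)-2-[(2S,4R)-2-acetyl-7-methyl-2-(3-methylbut-2-en-1-yl)-4-(prop-1-en-2-yl)oct-6-enoyl]-5-hydroxy-4-methyl-3-oxohexanoate (open triketone form; sodium enolate in the flask) | CC(=O)[C@](CC=C(C)C)(C[C@@H](CC=C(C)C)C(C)=C)C(=O)C(C(=O)OCC)C(=O)[C@@H](C)[C@@H](C)O | intermediate
26 | ethyl (2R,3S)-2,3-dimethyl-6-[(3R,5R)-8-methyl-3-(3-methylbut-2-en-1-yl)-2-oxo-5-(prop-1-en-2-yl)non-7-en-3-yl]-4-oxo-3,4-dihydro-2H-pyran-5-carboxylate | CC(=O)[C@](CC=C(C)C)(C[C@@H](CC=C(C)C)C(C)=C)C1=C(C(=O)OCC)C(=O)[C@@H](C)[C@@H](C)O1 | intermediate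
27 | (2R,3S,8R)-5-hydroxy-2,3-dimethyl-8-(3-methylbut-2-en-1-yl)-8-[(2R)-5-methyl-2-(prop-1-en-2-yl)hex-4-en-1-yl]-2,3-dihydro-4H-chromene-4,7(8H)-dione | C=C(C)[C@H](CC=C(C)C)C[C@@]1(CC=C(C)C)C(=O)C=C(O)C2=C1O[C@H](C)[C@H](C)C2=O | intermediate
28 | (E)-hex-2-enal | CCC/C=C/C=O | starting material
29 | (3R)-3-[(2R,3S,8R)-5-hydroxy-2,3-dimethyl-8-(3-methylbut-2-en-1-yl)-8-[(2R)-5-methyl-2-(prop-1-en-2-yl)hex-4-en-1-yl]-4,7-dioxo-3,4,7,8-tetrahydro-2H-chromen-6-yl]hexanal (open form) | C=C(C)[C@H](CC=C(C)C)C[C@@]1(CC=C(C)C)C(=O)C([C@H](CCC)CC=O)=C(O)C2=C1O[C@H](C)[C@H](C)C2=O | intermediate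
30 | (3R)-3-[(2R,3S,8R)-5-hydroxy-2,3-dimethyl-8-(3-methylbut-2-en-1-yl)-8-[(2R)-5-methyl-2-(prop-1-en-2-yl)hex-4-en-1-yl]-4,7-dioxo-3,4,7,8-tetrahydro-2H-chromen-6-yl]hexanoic acid | C=C(C)[C@H](CC=C(C)C)C[C@@]1(CC=C(C)C)C(=O)C([C@H](CCC)CC(=O)O)=C(O)C2=C1O[C@H](C)[C@H](C)C2=O | target

**Step count and risks**

Total step count: 16. Longest linear sequence: 12 steps (steps 1–4 then 9–16, or steps 5–16).

Most likely to fail, first: step 14. The acyl transfer onto the neopentyl-like ester carbonyl may be slow, so that β-elimination of the carboxylate from the β-acyloxy ketone takes over on warming. In the last stage, enolisation at C3 of the pyranone may cause epimerisation or retro-oxa-Michael ring opening. The fallback sets out from 24 and comes back at 27. The one-flask anionic cascade is given up and the two C–C bond formations are run as separate, isolated operations with an acid-mediated closure of the pyranone in between. The acyl shift is run under Lacey–Dieckmann conditions (KOt-Bu, t-BuOH/THF, rt) with neutral work-up, which should give the cyclic hemiketal of 25, ethyl (2R,3S)-6-hydroxy-2,3-dimethyl-6-[8-methyl-3-(3-methylbut-2-en-1-yl)-2-oxo-5-(prop-1-en-2-yl)non-7-en-3-yl]-4-oxotetrahydro-2H-pyran-5-carboxylate F1. Brønsted acid (PPTS, 4 Å molecular sieves, CH2Cl2) then dehydrates it to 26, which is purified. The Dieckmann closure is carried out on pure 26 with LiN(SiMe3)2 at −78 °C by inverse addition and a cold quench, so that the C3 centre sees strong base only briefly.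

Second: step 11. The lithio-enamine alkylation may show insufficient or reversed facial selectivity, N-alkylation may compete, and the amide base may trigger β-elimination in the acyloxy ester part. The fallback sets out from 16 and comes back at 20. Auxiliary control is given up: 16 is C-prenylated as its soft caesium enolate (Cs2CO3, prenyl bromide 4, DMF, 0 °C), which should give 20 together with its C2 epimer, prop-2-en-1-yl (2S,3R)-3-{[(2R,4R)-2-acetyl-7-methyl-2-(3-methylbut-2-en-1-yl)-4-(prop-1-en-2-yl)oct-6-enoyl]oxy}-2-methylbutanoate F2. Because three other stereocentres are fixed, the two are diastereomers and are separated by preparative HPLC. Steps 10 and 11 are then not needed.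

Third: step 15. The hindered, internally hydrogen-bonded enol may react slowly with the iminium ion, the substrate's own stereocentres may erode the facial selectivity, and a second addition may follow. The fallback sets out from 27 and comes back at 30. The side chain is introduced at the carboxylic acid oxidation level by N-heterocyclic carbene catalysis: 27 and hex-2-ynal with a chiral aminoindanol-derived triazolium salt (enantiomer chosen for the (R) centre) and catalytic i-Pr2NEt in toluene react through the α,β-unsaturated acyl azolium by Michael addition and lactonisation. This should give the enol δ-lactone of 30 closed between the carboxyl group and the C5 oxygen (a (4R)-4-propyl-3,4-dihydropyran-2-one ring fused at C5–C6) F3. Mild hydrolysis (LiOH, THF/H2O, 0 °C) opens the enol lactone to 30, so that 29 and step 16 are bypassed.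

Further compounds
F1 | step 14 | cyclic hemiketal of 25, ethyl (2R,3S)-6-hydroxy-2,3-dimethyl-6-[8-methyl-3-(3-methylbut-2-en-1-yl)-2-oxo-5-(prop-1-en-2-yl)non-7-en-3-yl]-4-oxotetrahydro-2H-pyran-5-carboxylate (mixture at C5 and C6) | CC(=O)[C@](CC=C(C)C)(C[C@@H](CC=C(C)C)C(C)=C)C1(O)C(C(=O)OCC)C(=O)[C@@H](C)[C@@H](C)O1
F2 | step 11 | prop-2-en-1-yl (2S,3R)-3-{[(2R,4R)-2-acetyl-7-methyl-2-(3-methylbut-2-en-1-yl)-4-(prop-1-en-2-yl)oct-6-enoyl]oxy}-2-methylbutanoate | CC(=O)[C@@](CC=C(C)C)(C[C@@H](CC=C(C)C)C(C)=C)C(=O)O[C@H](C)[C@H](C)C(=O)OCC=C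
F3 | step 15 | enol δ-lactone of 30 closed between the carboxyl group and the C5 oxygen | C=C(C)[C@H](CC=C(C)C)C[C@@]1(CC=C(C)C)C(=O)C3=C(OC(=O)C[C@H]3CCC)C2=C1O[C@H](C)[C@H](C)C2=O
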